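The route disconnects the O1–C2 bond of the γ-lactone ring (O1, C2 carrying the chain, C3 carrying the carboxyl, C4, C5 carbonyl). C2 is the γ carbon of the C5 carboxyl, so this C–O bond can be forged at a plain CH2 group. One manganese-catalysed, carboxylate-directed C–H oxidation forms O1–C2, closes the ring and sets C2 trans to C3. The precursor is an (R)-2-alkylsuccinic acid 1-tert-butyl ester with a free CH2CO2H arm and a free methyl ketone at the chain end, made by Stobbe condensation and asymmetric hydrogenation; the ketone travels as a Weinreb amide until just before. Ketal protection, C4 methylenation and acidolysis finish the synthesis.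

Key step: step 6

Remark: lactone numbering (O1, C2, C3, C4, C5) is used throughout, also for open-chain compounds (C2 = C4 of acid 10); the half-ester that leads to the (2R,3S) lactone is R, because CH2CO2H outranks the alkyl chain there, whereas in the lactone C2 outranks C4 and the same arrangement reads S.

Step 1
Reactants: 1 ω-pentadecalactone; 2 N,O-dimethylhydroxylamine hydrochloride
Product: 3 15-hydroxy-N-methoxy-N-methylpentadecanamide
Conditions: i-PrMgCl (3 equiv), THF, −20 to 0 °C; aq. NH4Cl
Reagents that add atoms: N,O-dimethylhydroxylamine hydrochloride, CNOC.Cl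
Why: The chloromagnesium amide formed in the flask opens the unstrained macrolactone like an ordinary ester (Weinreb amide synthesis by ester aminolysis), and the chelated amide does not react further.

Step 2
Reactants: 3 15-hydroxy-N-methoxy-N-methylpentadecanamide
Product: 4 N-methoxy-N-methyl-15-oxopentadecanamide
Conditions: TEMPO (10 mol %), PhI(OAc)2 (1.1 equiv), CH2Cl2, rt
Reagents that add atoms: none
Why: Oxoammonium-mediated (TEMPO) oxidation of a primary alcohol stops at the aldehyde when water is absent and leaves the Weinreb amide untouched.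

Step 3
Reactants: 4 N-methoxy-N-methyl-15-oxopentadecanamide; 5 di-tert-butyl succinate
Product: 7 (3E)-3-(tert-butoxycarbonyl)-18-[methoxy(methyl)amino]-18-oxooctadec-3-enoic acid, via racemic paraconate lactone 6 (not isolated)
Conditions: KOtBu (1.3 equiv), t-BuOH, rt to 45 °C, slow addition of 4; then aq. HCl to pH 3
Reagents that add atoms: none
Why: Stobbe condensation, in which aldol addition of the succinate enolate, lactonisation to 6 with loss of tert-butoxide and E1cB opening of that lactone place the free acid on the CH2 arm and the ester on the alkene carbon; the E isomer should predominate, the E/Z mixture is carried on, and the tertiary amide is inert to alkoxide.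

Step 4
Reactants: 7 (3E)-3-(tert-butoxycarbonyl)-18-[methoxy(methyl)amino]-18-oxooctadec-3-enoic acid
Product: 8 (3R)-3-(tert-butoxycarbonyl)-18-[methoxy(methyl)amino]-18-oxooctadecanoic acid
Conditions: [Rh(cod)((S,S)-Et-DuPhos)]BF4 (1 mol %), H2 (5 bar), NaOMe (0.1 equiv), MeOH, rt
Reagents that add atoms: none
Why: Rhodium-bisphospholane asymmetric hydrogenation of a β-substituted itaconate half-ester, in which the carboxylate chelates the metal and the ligand fixes the face of hydrogen delivery so that E and Z isomers converge on the R centre at C3; the (S,S) ligand is chosen by analogy with enamide-type binding, and the (R,R) complex would be used if the sense proved opposite.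

Step 5
Reactants: 8 (3R)-3-(tert-butoxycarbonyl)-18-[methoxy(methyl)amino]-18-oxooctadecanoic acid; 9 methylmagnesium bromide
Product: 10 (3R)-3-(tert-butoxycarbonyl)-18-oxononadecanoic acid
Conditions: MeMgBr (3.5 equiv), THF, −20 to 0 °C; aq. citric acid
Reagents that add atoms: methylmagnesium bromide, C[Mg]Br
Why: Weinreb ketone synthesis, in which the Grignard reagent first deprotonates the acid and then adds once to the N-methoxy amide to give a chelated tetrahedral intermediate that releases the methyl ketone only on work-up, while the carboxylate and the hindered tert-butyl ester do not react at this temperature.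

Step 6
Reactants: 10 (3R)-3-(tert-butoxycarbonyl)-18-oxononadecanoic acid
Product: 11 tert-butyl (2R,3S)-5-oxo-2-(14-oxopentadecyl)oxolane-3-carboxylate
Conditions: Mn(CF3SO3)2(L) (2 mol %; L = matched enantiomer of N,N'-bis[(5-triisopropylsilylpyridin-2-yl)methyl]-2,2'-bipyrrolidine, found by running both), 50% aq. H2O2 (2 equiv, syringe pump), (CF3)2CHOH, 0 °C
Reagents that add atoms: none
Why: The free C5 carboxylate binds the divalent manganese centre and assists heterolysis of H2O2 to a formally pentavalent manganese-oxo carboxylate, which abstracts one C2 hydrogen by intramolecular 1,7-hydrogen atom transfer. The bound carboxylate oxygen is then transferred to the C2 radical (carboxylate rebound), so the five-membered ring O1–C2–C3–C4–C5 closes by C–O bond formation at the radical carbon with C3 and C4 as tether, the ring oxygen coming from the acid and H2O2 ending as water. The closest known reaction type is the manganese-catalysed, carboxylic-acid-directed γ-lactonisation of unactivated methylene C–H bonds with H2O2; what is extrapolated here is an acid with an ester on the β carbon, whose inductive deactivation of C2–H is the open point. The new C2 centre (R) is set by which diastereotopic hydrogen is removed, since rebound is faster than inversion of the radical; the chiral ligand, matched with the existing C3 centre, controls this, and the preference for chain and ester to lie anti in the ring-forming transition state works in the same direction, giving the trans lactone. Site selectivity over the thirteen remaining chain methylenes is needed and is secured by intramolecular delivery, because only the C5 acid can bind (the tert-butyl ester cannot) and C2 is its only γ carbon; the ketone is left free because it deactivates its end of the chain, whereas a ketal would add hydridic C–H bonds and is acid-labile. C3 is not touched, and any cis lactone is removed by chromatography and not epimerised, since epimerisation at C3 would lead into the enantiomeric series.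

Step 7
Reactants: 11 tert-butyl (2R,3S)-5-oxo-2-(14-oxopentadecyl)oxolane-3-carboxylate
Product: 12 tert-butyl (2R,3S)-2-[13-(2-methyl-1,3-dioxolan-2-yl)tridecyl]-5-oxooxolane-3-carboxylate
Conditions: HOCH2CH2OH, PPTS (cat.), benzene, reflux, Dean–Stark
Reagents that add atoms: ethylene glycol, OCCO
Why: Acid-catalysed ketalisation driven by azeotropic removal of water, in which the weak acid PPTS leaves the tert-butyl ester and the lactone intact and the ketal blocks ketone enolisation in step 8.

Step 8
Reactants: 12 tert-butyl (2R,3S)-2-[13-(2-methyl-1,3-dioxolan-2-yl)tridecyl]-5-oxooxolane-3-carboxylate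
Product: 13 tert-butyl (2R,3S,4R)-4-[(dimethylamino)methyl]-2-[13-(2-methyl-1,3-dioxolan-2-yl)tridecyl]-5-oxooxolane-3-carboxylate
Conditions: LiN(i-Pr)2 (1.1 equiv), THF, −78 °C; then CH2=NMe2+ I−, −78 to 0 °C
Reagents that add atoms: dimethylmethyleneiminium iodide, C=[N+](C)C.[I-]
Why: Irreversible kinetic deprotonation should occur at the C4 methylene, the more acidic (lactone) and less hindered site compared with the tertiary C3–H beside the tert-butyl ester, and the lithium enolate is aminomethylated by the iminium salt (Mannich reaction) anti to the C3 substituent; the new C4 centre is erased in step 9.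

Step 9
Reactants: 13 tert-butyl (2R,3S,4R)-4-[(dimethylamino)methyl]-2-[13-(2-methyl-1,3-dioxolan-2-yl)tridecyl]-5-oxooxolane-3-carboxylate
Product: 15 tert-butyl (2R,3S)-4-methylidene-2-[13-(2-methyl-1,3-dioxolan-2-yl)tridecyl]-5-oxooxolane-3-carboxylate, via quaternary ammonium iodide 14 (not isolated)
Conditions: MeI, MeOH, rt; then aq. NaHCO3, EtOAc, rt
Reagents that add atoms: none
Why: N-Methylation turns the amine into a leaving group β to the lactone carbonyl, and bicarbonate induces E1cB elimination of trimethylamine to the exocyclic alkene under conditions too mild to epimerise C3 or to move the double bond into the ring.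

Step 10
Reactants: 15 tert-butyl (2R,3S)-4-methylidene-2-[13-(2-methyl-1,3-dioxolan-2-yl)tridecyl]-5-oxooxolane-3-carboxylate
Product: 16 (2R,3S)-4-methylidene-5-oxo-2-(14-oxopentadecyl)oxolane-3-carboxylic acid
Conditions: CF3CO2H–H2O (9:1), 0 °C to rt
Reagents that add atoms: water, O
Why: Acidolysis of the tert-butyl ester (loss of 2-methylpropene via the tert-butyl cation) and acid-catalysed hydrolysis of the dioxolane proceed in the same medium, and neither the α-methylene lactone nor the C2 and C3 centres are affected by acid.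

Compound list
1 | ω-pentadecalactone (oxacyclohexadecan-2-one) | O=C1CCCCCCCCCCCCCCO1 | starting material
2 | N,O-dimethylhydroxylamine hydrochloride | CNOC.Cl | starting material
3 | 15-hydroxy-N-methoxy-N-methylpentadecanamide | CON(C)C(=O)CCCCCCCCCCCCCCO | intermediate
4 | N-methoxy-N-methyl-15-oxopentadecanamide | CON(C)C(=O)CCCCCCCCCCCCCC=O | intermediate
5 | di-tert-butyl succinate | CC(C)(C)OC(=O)CCC(=O)OC(C)(C)C | starting material
6 | tert-butyl 2-{14-[methoxy(methyl)amino]-14-oxotetradecyl}-5-oxooxolane-3-carboxylate (racemic Stobbe lactone, diastereomer mixture, not isolated) | CON(C)C(=O)CCCCCCCCCCCCCC1OC(=O)CC1C(=O)OC(C)(C)C | intermediate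
7 | (3E)-3-(tert-butoxycarbonyl)-18-[methoxy(methyl)amino]-18-oxooctadec-3-enoic acid | OC(=O)C/C(=C\CCCCCCCCCCCCCC(=O)N(C)OC)C(=O)OC(C)(C)C | intermediate
8 | (3R)-3-(tert-butoxycarbonyl)-18-[methoxy(methyl)amino]-18-oxooctadecanoic acid | OC(=O)C[C@H](C(=O)OC(C)(C)C)CCCCCCCCCCCCCCC(=O)N(C)OC | intermediate
9 | methylmagnesium bromide | C[Mg]Br | starting material
10 | (3R)-3-(tert-butoxycarbonyl)-18-oxononadecanoic acid | OC(=O)C[C@H](C(=O)OC(C)(C)C)CCCCCCCCCCCCCCC(C)=O | intermediate
11 | tert-butyl (2R,3S)-5-oxo-2-(14-oxopentadecyl)oxolane-3-carboxylate (trans) | C1C(=O)O[C@H](CCCCCCCCCCCCCC(C)=O)[C@H]1C(=O)OC(C)(C)C | intermediate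
12 | tert-butyl (2R,3S)-2-[13-(2-methyl-1,3-dioxolan-2-yl)tridecyl]-5-oxooxolane-3-carboxylate | C1C(=O)O[C@H](CCCCCCCCCCCCCC2(C)OCCO2)[C@H]1C(=O)OC(C)(C)C | intermediate
13 | tert-butyl (2R,3S,4R)-4-[(dimethylamino)methyl]-2-[13-(2-methyl-1,3-dioxolan-2-yl)tridecyl]-5-oxooxolane-3-carboxylate (expected major C4 epimer) | CN(C)C[C@@H]1C(=O)O[C@H](CCCCCCCCCCCCCC2(C)OCCO2)[C@H]1C(=O)OC(C)(C)C | intermediate
14 | {[(2R,3S,4R)-3-(tert-butoxycarbonyl)-2-[13-(2-methyl-1,3-dioxolan-2-yl)tridecyl]-5-oxooxolan-4-yl]methyl}trimethylammonium iodide (not isolated) | C[N+](C)(C)C[C@@H]1C(=O)O[C@H](CCCCCCCCCCCCCC2(C)OCCO2)[C@H]1C(=O)OC(C)(C)C.[I-] | intermediate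
15 | tert-butyl (2R,3S)-4-methylidene-2-[13-(2-methyl-1,3-dioxolan-2-yl)tridecyl]-5-oxooxolane-3-carboxylate | C=C1C(=O)O[C@H](CCCCCCCCCCCCCC2(C)OCCO2)[C@H]1C(=O)OC(C)(C)C | intermediate
16 | (2R,3S)-4-methylidene-5-oxo-2-(14-oxopentadecyl)oxolane-3-carboxylic acid | C=C1C(=O)O[C@H](CCCCCCCCCCCCCC(C)=O)[C@H]1C(=O)O | target

Total step count: 10. Longest linear sequence: 10 steps (from 1).

Steps most likely to fail

1. Step 6. The ester on C3 may slow hydrogen abstraction at C2 so far that undirected oxidation of remote chain methylenes or plain recovery of 10 prevails, or the wrong diastereotopic hydrogen may be removed and the cis lactone form. The fallback builds the lactone by an auxiliary-controlled aldol reaction; it sets out from 3 and returns at 12.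
   - MeMgBr (9) converts 3 into 16-hydroxyhexadecan-2-one F1.
   - Ethylene glycol with PPTS gives 14-(2-methyl-1,3-dioxolan-2-yl)tetradecan-1-ol F2.
   - Parikh–Doering oxidation (SO3·pyridine, DMSO, i-Pr2NEt) gives 14-(2-methyl-1,3-dioxolan-2-yl)tetradecanal F3.
   - The succinyl imide methyl 4-[(4S)-4-benzyl-2-oxo-1,3-oxazolidin-3-yl]-4-oxobutanoate F4 is made from (4S)-4-benzyl-1,3-oxazolidin-2-one, n-BuLi and methyl 4-chloro-4-oxobutanoate. Its dibutylboron enolate (Bu2BOSO2CF3, i-Pr2NEt, CH2Cl2, −78 °C) should add to F3 to give the syn-aldol adduct methyl (3S,4R)-3-{[(4S)-4-benzyl-2-oxo-1,3-oxazolidin-3-yl]carbonyl}-4-hydroxy-17-(2-methyl-1,3-dioxolan-2-yl)heptadecanoate F5.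
   - F5 should lactonise onto its methyl ester (on standing or with a trace of PPTS) to the trans lactone imide (4S)-4-benzyl-3-{(2R,3S)-2-[13-(2-methyl-1,3-dioxolan-2-yl)tridecyl]-5-oxooxolane-3-carbonyl}-1,3-oxazolidin-2-one F6.
   - LiOH/H2O2 (THF–H2O, 0 °C, acidification to pH 4) removes the auxiliary to give (2R,3S)-2-[13-(2-methyl-1,3-dioxolan-2-yl)tridecyl]-5-oxooxolane-3-carboxylic acid F7.
   - O-tert-Butyl-N,N'-diisopropylisourea (CH2Cl2, rt) esterifies F7 to 12.

2. Step 8. Deprotonation may compete at C3, followed by β-elimination of the lactone carboxylate and ring opening, or the exocyclic alkene may later migrate into the ring under base. The fallback methylenates the free acid, whose C3 carboxylate blocks C3 deprotonation and directs carboxylation to C4; it sets out from 11 and returns at 16.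
   - CF3CO2H/CH2Cl2 gives (2R,3S)-5-oxo-2-(14-oxopentadecyl)oxolane-3-carboxylic acid F8.
   - Noyori ketalisation (1,2-bis(trimethylsilyloxy)ethane, cat. Me3SiOSO2CF3, CH2Cl2, −78 °C, aqueous work-up) gives the ketal acid F7 described above.
   - MeOMgOCO2Me (Stiles reagent) in DMF at 130 °C, then cold acidification, gives (2R,3S)-2-[13-(2-methyl-1,3-dioxolan-2-yl)tridecyl]-5-oxooxolane-3,4-dicarboxylic acid F9.
   - Formaldehyde, N-methylaniline, NaOAc and AcOH at rt effect decarboxylative Mannich methylenation to (2R,3S)-4-methylidene-2-[13-(2-methyl-1,3-dioxolan-2-yl)tridecyl]-5-oxooxolane-3-carboxylic acid F10.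
   - Dilute aqueous HCl in THF removes the ketal to give 16. Ketal lost earlier in the acidic work-ups is harmless, because the malonic half-acid should react much faster than a methyl ketone.

3. Step 3. Self-condensation of the enolisable aldehyde and migration of the double bond out of conjugation in the alkoxide medium may erode the supply and the quality of the hydrogenation substrate. The fallback is an olefination; it sets out from 4 and returns at 7.
   - The phosphonate 1-tert-butyl 4-methyl 2-(diethoxyphosphoryl)butanedioate F11 is made from tert-butyl diethylphosphonoacetate, NaH and methyl bromoacetate.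
   - Horner–Wadsworth–Emmons reaction of 4 with F11 (NaH, THF, 0 °C, or LiCl/DBU) gives 1-tert-butyl 4-methyl (2E)-2-{15-[methoxy(methyl)amino]-15-oxopentadecylidene}butanedioate F12.
   - LiOH (1 equiv, THF–H2O, 0 °C) hydrolyses the unhindered, non-conjugated methyl ester selectively to give 7.

Further compounds
F1 | step 6 | 16-hydroxyhexadecan-2-one | CC(=O)CCCCCCCCCCCCCCO
F2 | step 6 | 14-(2-methyl-1,3-dioxolan-2-yl)tetradecan-1-ol | CC1(CCCCCCCCCCCCCCO)OCCO1
F3 | step 6 | 14-(2-methyl-1,3-dioxolan-2-yl)tetradecanal | CC1(CCCCCCCCCCCCCC=O)OCCO1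
F4 | step 6 | methyl 4-[(4S)-4-benzyl-2-oxo-1,3-oxazolidin-3-yl]-4-oxobutanoate | COC(=O)CCC(=O)N1[C@@H](Cc2ccccc2)COC1=O
F5 | step 6 | methyl (3S,4R)-3-{[(4S)-4-benzyl-2-oxo-1,3-oxazolidin-3-yl]carbonyl}-4-hydroxy-17-(2-methyl-1,3-dioxolan-2-yl)heptadecanoate | COC(=O)C[C@H](C(=O)N1[C@@H](Cc2ccccc2)COC1=O)[C@H](O)CCCCCCCCCCCCCC3(C)OCCO3
F6 | step 6 | (4S)-4-benzyl-3-{(2R,3S)-2-[13-(2-methyl-1,3-dioxolan-2-yl)tridecyl]-5-oxooxolane-3-carbonyl}-1,3-oxazolidin-2-one | C1C(=O)O[C@H](CCCCCCCCCCCCCC2(C)OCCO2)[C@H]1C(=O)N3[C@@H](Cc4ccccc4)COC3=O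
F7 | step 6 | (2R,3S)-2-[13-(2-methyl-1,3-dioxolan-2-yl)tridecyl]-5-oxooxolane-3-carboxylic acid | C1C(=O)O[C@H](CCCCCCCCCCCCCC2(C)OCCO2)[C@H]1C(=O)O
F8 | step 8 | (2R,3S)-5-oxo-2-(14-oxopentadecyl)oxolane-3-carboxylic acid | C1C(=O)O[C@H](CCCCCCCCCCCCCC(C)=O)[C@H]1C(=O)O
F9 | step 8 | (2R,3S)-2-[13-(2-methyl-1,3-dioxolan-2-yl)tridecyl]-5-oxooxolane-3,4-dicarboxylic acid (C4 epimers) | OC(=O)C1C(=O)O[C@H](CCCCCCCCCCCCCC2(C)OCCO2)[C@H]1C(=O)O
F10 | step 8 | (2R,3S)-4-methylidene-2-[13-(2-methyl-1,3-dioxolan-2-yl)tridecyl]-5-oxooxolane-3-carboxylic acid | C=C1C(=O)O[C@H](CCCCCCCCCCCCCC2(C)OCCO2)[C@H]1C(=O)O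
F11 | step 3 | 1-tert-butyl 4-methyl 2-(diethoxyphosphoryl)butanedioate (racemic) | CCOP(=O)(OCC)C(CC(=O)OC)C(=O)OC(C)(C)C
F12 | step 3 | 1-tert-butyl 4-methyl (2E)-2-{15-[methoxy(methyl)amino]-15-oxopentadecylidene}butanedioate | COC(=O)C/C(=C\CCCCCCCCCCCCCC(=O)N(C)OC)C(=O)OC(C)(C)C
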